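Locants follow spiro[cyclohex-3-ene-1,5'-indene]. The six-membered carbocycle is closed last, between the carbinol carbon C7' and the ring-fusion methine C7a'. The array C7'(OH)(CH3)–C7a'H–C1'H2–C2'H2, which spans both carbocycles, is read as a homoallylic tertiary alcohol, the adduct of a methyl ketone and an allyl metal. A palladium-catalysed umpolung of an allylic alcohol to an E-allylborane followed by intramolecular allylboration therefore forms C7'–C7a', sets both of these stereocentres from the one at C3a', and leaves the vinyl group from which the cyclopentanone is made by hydroacylation. The precursor is an open-chain keto allylic alcohol on the enantioenriched quaternary carbon of a diprenylated acylphloroglucinol.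

Key step: step 7

Remark: the acylated triketone is written throughout as the enol tautomer of the target SMILES; its other tautomers, and the cyclic hemiacetals that the side-chain aldehydes form with the enol, are the same compounds. C6 of the cyclohexenedione numbering used for 3–13 becomes the spiro carbon.

Step 1
Reactants: 1 phlorisovalerophenone; 2 prenyl bromide
Product: 3 3-hydroxy-2-(3-methylbutanoyl)-4,4-bis(3-methylbut-2-en-1-yl)cyclohex-2-ene-1,5-dione
Conditions: NaOMe (2.2 equiv), 2 (2.1 equiv), MeOH, 0 °C to rt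
Reagents that add atoms: prenyl bromide, CC(C)=CCBr
Why: Alkylative dearomatisation (double C-prenylation) of the acylphloroglucinol phenoxide; the geminal diprenyl trione is expected together with the aromatic 3,5-diprenyl isomer and O-alkylated material and should be separable from them by chromatography.

Step 2
Reactants: 3; 4 acrolein
Product: 5 3-hydroxy-2-(3-methylbutanoyl)-4,4-bis(3-methylbut-2-en-1-yl)-6-(3-oxopropyl)cyclohex-2-ene-1,5-dione (C6 configurationally labile)
Conditions: 4 (1.05 equiv), Et3N (10 mol %), THF, 0 °C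
Reagents that add atoms: acrolein, C=CC=O
Why: Michael addition of C6, the only ring carbon of 3 that still carries hydrogen, to the enal; one equivalent at low temperature should limit double addition.

Step 3
Reactants: 5; 6 allyl methyl carbonate
Product: 7 (6S)-6-allyl-3-hydroxy-2-(3-methylbutanoyl)-4,4-bis(3-methylbut-2-en-1-yl)-6-(3-oxopropyl)cyclohex-2-ene-1,5-dione
Conditions: Pd2(dba)3·CHCl3 (2.5 mol %), trans-N,N'-bis(2-diphenylphosphinobenzoyl)cyclohexane-1,2-diamine (7.5 mol %), 6 (1.3 equiv), CH2Cl2, 0 °C
Reagents that add atoms: allyl methyl carbonate, C=CCOC(=O)OC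
Why: Tsuji–Trost asymmetric allylic alkylation of the prochiral C6 enolate (base is the methoxide released from 6); O-allylation is reversible under palladium and funnels to the C-allyl product, and the ligand pocket is expected to distinguish the two enolate faces because one flank is a carbon bearing two prenyl chains and the other a flat acyl-enol; the ligand enantiomer is the one found to give 6S, which sets the spiro carbon.

Step 4
Reactants: 7
Product: 8 (6S)-3-hydroxy-2-(3-methylbutanoyl)-4,4-bis(3-methylbut-2-en-1-yl)-6-(2-oxopropyl)-6-(3-oxopropyl)cyclohex-2-ene-1,5-dione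
Conditions: PdCl2 (10 mol %), CuCl (1 equiv), O2 (1 atm), DMF/H2O 7:1, rt
Reagents that add atoms: water, O
Why: Tsuji–Wacker oxidation; only the monosubstituted terminal alkene is hydroxypalladated (Markovnikov, giving the methyl ketone), the trisubstituted prenyl alkenes should be inert.

Step 5
Reactants: 8; 9 formaldehyde
Product: 10 (6S)-6-[(2R)-2-formyl-3-hydroxypropyl]-3-hydroxy-2-(3-methylbutanoyl)-4,4-bis(3-methylbut-2-en-1-yl)-6-(2-oxopropyl)cyclohex-2-ene-1,5-dione
Conditions: (S)-α,α-diphenylprolinol trimethylsilyl ether (20 mol %), 37% aqueous HCHO, pH 7 phosphate buffer, toluene, rt; used without storage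
Reagents that add atoms: formaldehyde, C=O
Why: Enamine-catalysed α-hydroxymethylation (cross-aldol with formaldehyde); the aldehyde, not the methyl ketone, forms the enamine, and the diarylmethyl group of the (S)-catalyst shields the Re face of the E-enamine carbon so that formaldehyde should add to the Si face, giving the 2R centre (later C3a').

Step 6
Reactants: 10; 11 vinyl bromide
Product: 12 (6S)-3-hydroxy-6-[(2R)-3-hydroxy-2-(hydroxymethyl)pent-4-en-1-yl]-2-(3-methylbutanoyl)-4,4-bis(3-methylbut-2-en-1-yl)-6-(2-oxopropyl)cyclohex-2-ene-1,5-dione (both epimers at the allylic carbinol)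
Conditions: CrCl2 (4 equiv), NiCl2 (1 mol %), 11 (3 equiv), DMF, rt
Reagents that add atoms: vinyl bromide, C=CBr
Why: Nozaki–Hiyama–Kishi vinylation; the vinylchromium reagent adds to aldehydes and leaves ketones and free hydroxyls untouched, and the new carbinol centre need not be controlled because it is erased in step 7.

Step 7
Reactants: 12
Product: 14 (6S,8S,9R,10R)-9-ethenyl-3,10-dihydroxy-8-(hydroxymethyl)-10-methyl-2-(3-methylbutanoyl)-4,4-bis(3-methylbut-2-en-1-yl)spiro[5.5]undec-2-ene-1,5-dione, via E-allyldiethylborane 13 (not isolated)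
Conditions: Pd(PPh3)4 (5 mol %), Et3B (4 equiv), THF, 25 to 45 °C; then H2O
Reagents that add atoms: none
Why: Zerovalent palladium ionises the Et3B-activated allylic alcohol to a π-allyl complex, allyl–ethyl exchange with Et3B gives the E-allylborane 13, and its γ-carbon (later C9) adds to the methyl ketone through a closed six-membered B–O chair; the closest known reaction types are the palladium-catalysed umpolung allylation of aldehydes and ketones with allylic alcohols and the ring-forming allylboration of E-allylboron compounds to trans-2-vinylcycloalkanols. The carbocycle closes in 6-exo-trig mode at the carbonyl carbon, as a chair trans-fused to the boron-containing chair (Zimmerman–Traxler arrangement). C9 is controlled by the resident C8 centre, whose hydroxymethyl arm takes an equatorial site and places the vinyl group trans to it; C10 is controlled by the E-geometry and the closed transition state, which put the carbinol oxygen equatorial and anti to the vinyl group and the small methyl group axial. The step needs γ- rather than α-attack (six- versus eight-membered ring) and attack on the methyl ketone rather than on the C5 ring ketone, which is flanked by two quaternary carbons, or on the boron-bound triketone enolate. O-Allylation of that enolate by the π-allyl complex is reversible and should return material to the productive path.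

Step 8
Reactants: 14
Product: 15 (6S,8S,9R,10R)-9-ethenyl-3,10-dihydroxy-10-methyl-2-(3-methylbutanoyl)-4,4-bis(3-methylbut-2-en-1-yl)-1,5-dioxospiro[5.5]undec-2-ene-8-carbaldehyde
Conditions: TEMPO (10 mol %), PhI(OAc)2 (1.2 equiv), CH2Cl2, rt
Reagents that add atoms: none
Why: Oxoammonium-mediated oxidation is selective for the primary alcohol over the tertiary one and the alkenes; the formyl-bearing carbon is epimerisable, but the equatorial formyl group trans to the vinyl group is the stable arrangement.

Step 9
Reactants: 15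
Product: 16 (1S,3a'S,7'R,7a'R)-4,7'-dihydroxy-7'-methyl-3-(3-methylbutanoyl)-5,5-bis(3-methylbut-2-en-1-yl)spiro[cyclohex-3-ene-1,5'-octahydroindene]-2,3',6-trione (trans ring fusion)
Conditions: [Rh(dppe)]ClO4 (5 mol %; dppe = Ph2PCH2CH2PPh2), CH2Cl2, rt
Reagents that add atoms: none
Why: Rhodium-catalysed intramolecular hydroacylation of a 4-pentenal to a cyclopentanone; joining the equatorial formyl and vinyl groups gives the trans-fused hydrindanone without base, so C3a' should not epimerise, and the trisubstituted prenyl alkenes are too hindered and too remote to insert.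

Step 10
Reactants: 16; 17 methylmagnesium bromide
Product: 18 CNP0198642.3, (1S,3'R,3a'S,7'R,7a'R)-3',4,7'-trihydroxy-3',7'-dimethyl-3-(3-methylbutanoyl)-5,5-bis(3-methylbut-2-en-1-yl)spiro[cyclohex-3-ene-1,5'-octahydroindene]-2,6-dione
Conditions: CeCl3 (6 equiv), 17 (6 equiv), THF, −78 °C; then aqueous NH4Cl
Reagents that add atoms: methylmagnesium bromide, C[Mg]Br
Why: Organocerium 1,2-addition, non-basic so that the α-centre C3a' is not enolised; the α-face of the C3' carbonyl is screened by the axial H-7a' that lies 1,3 to it across the five-membered ring, so methyl should enter cis to H-3a' and give the 3'R carbinol, while the triketone is protected as its enolate and the C6 ring ketone by its two quaternary neighbours.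

Compound list
1 | phlorisovalerophenone, 3-methyl-1-(2,4,6-trihydroxyphenyl)butan-1-one | CC(C)CC(=O)c1c(O)cc(O)cc1O | starting material
2 | prenyl bromide, 1-bromo-3-methylbut-2-ene | CC(C)=CCBr | starting material
3 | 3-hydroxy-2-(3-methylbutanoyl)-4,4-bis(3-methylbut-2-en-1-yl)cyclohex-2-ene-1,5-dione | CC(C)=CCC1(CC=C(C)C)C(=O)CC(=O)C(C(=O)CC(C)C)=C1O | intermediate
4 | acrolein, prop-2-enal | C=CC=O | starting material
5 | 3-hydroxy-2-(3-methylbutanoyl)-4,4-bis(3-methylbut-2-en-1-yl)-6-(3-oxopropyl)cyclohex-2-ene-1,5-dione | CC(C)=CCC1(CC=C(C)C)C(=O)C(CCC=O)C(=O)C(C(=O)CC(C)C)=C1O | intermediate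
6 | allyl methyl carbonate | C=CCOC(=O)OC | starting material
7 | (6S)-6-allyl-3-hydroxy-2-(3-methylbutanoyl)-4,4-bis(3-methylbut-2-en-1-yl)-6-(3-oxopropyl)cyclohex-2-ene-1,5-dione | CC(C)=CCC1(CC=C(C)C)C(=O)[C@@](CC=C)(CCC=O)C(=O)C(C(=O)CC(C)C)=C1O | intermediate
8 | (6S)-3-hydroxy-2-(3-methylbutanoyl)-4,4-bis(3-methylbut-2-en-1-yl)-6-(2-oxopropyl)-6-(3-oxopropyl)cyclohex-2-ene-1,5-dione | CC(C)=CCC1(CC=C(C)C)C(=O)[C@@](CC(C)=O)(CCC=O)C(=O)C(C(=O)CC(C)C)=C1O | intermediate
9 | formaldehyde | C=O | starting material
10 | (6S)-6-[(2R)-2-formyl-3-hydroxypropyl]-3-hydroxy-2-(3-methylbutanoyl)-4,4-bis(3-methylbut-2-en-1-yl)-6-(2-oxopropyl)cyclohex-2-ene-1,5-dione | CC(C)=CCC1(CC=C(C)C)C(=O)[C@@](CC(C)=O)(C[C@H](CO)C=O)C(=O)C(C(=O)CC(C)C)=C1O | intermediate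
11 | vinyl bromide, bromoethene | C=CBr | starting material
12 | (6S)-3-hydroxy-6-[(2R)-3-hydroxy-2-(hydroxymethyl)pent-4-en-1-yl]-2-(3-methylbutanoyl)-4,4-bis(3-methylbut-2-en-1-yl)-6-(2-oxopropyl)cyclohex-2-ene-1,5-dione, both epimers at the allylic carbinol | CC(C)=CCC1(CC=C(C)C)C(=O)[C@@](CC(C)=O)(C[C@H](CO)C(O)C=C)C(=O)C(C(=O)CC(C)C)=C1O | intermediate
13 | E-allyldiethylborane, (6S)-6-[(2S,3E)-5-(diethylboranyl)-2-(hydroxymethyl)pent-3-en-1-yl]-3-hydroxy-2-(3-methylbutanoyl)-4,4-bis(3-methylbut-2-en-1-yl)-6-(2-oxopropyl)cyclohex-2-ene-1,5-dione | CC(C)=CCC1(CC=C(C)C)C(=O)[C@@](CC(C)=O)(C[C@H](CO)/C=C/CB(CC)CC)C(=O)C(C(=O)CC(C)C)=C1O | intermediate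
14 | (6S,8S,9R,10R)-9-ethenyl-3,10-dihydroxy-8-(hydroxymethyl)-10-methyl-2-(3-methylbutanoyl)-4,4-bis(3-methylbut-2-en-1-yl)spiro[5.5]undec-2-ene-1,5-dione | CC(C)=CCC1(CC=C(C)C)C(=O)[C@@]2(C[C@H](CO)[C@@H](C=C)[C@](C)(O)C2)C(=O)C(C(=O)CC(C)C)=C1O | intermediate
15 | (6S,8S,9R,10R)-9-ethenyl-3,10-dihydroxy-10-methyl-2-(3-methylbutanoyl)-4,4-bis(3-methylbut-2-en-1-yl)-1,5-dioxospiro[5.5]undec-2-ene-8-carbaldehyde | CC(C)=CCC1(CC=C(C)C)C(=O)[C@@]2(C[C@H](C=O)[C@@H](C=C)[C@](C)(O)C2)C(=O)C(C(=O)CC(C)C)=C1O | intermediate
16 | (1S,3a'S,7'R,7a'R)-4,7'-dihydroxy-7'-methyl-3-(3-methylbutanoyl)-5,5-bis(3-methylbut-2-en-1-yl)spiro[cyclohex-3-ene-1,5'-octahydroindene]-2,3',6-trione, trans-fused | CC(C)=CCC1(CC=C(C)C)C(=O)[C@@]2(C[C@H]3[C@@H](CCC3=O)[C@](C)(O)C2)C(=O)C(C(=O)CC(C)C)=C1O | intermediate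
17 | methylmagnesium bromide | C[Mg]Br | starting material
18 | CNP0198642.3, (1S,3'R,3a'S,7'R,7a'R)-3',4,7'-trihydroxy-3',7'-dimethyl-3-(3-methylbutanoyl)-5,5-bis(3-methylbut-2-en-1-yl)spiro[cyclohex-3-ene-1,5'-octahydroindene]-2,6-dione | CC(C)=CCC1(CC=C(C)C)C(=O)[C@@]2(C[C@H]3[C@@H](CC[C@@]3(C)O)[C@](C)(O)C2)C(=O)C(C(=O)CC(C)C)=C1O | target

Total steps: 10. Longest linear sequence: 10 steps (1 to 18).

Steps most likely to fail

Step 3. The chiral pocket may discriminate the two faces of the planar C6 enolate poorly, so that the 6-epimer forms and is carried into a diastereomeric series. The fallback sets out from 3 and moves the stereo-determining event to the other C–C bond at C6. Allylation of 3 with 6 and Pd(PPh3)4 without a chiral ligand gives 6-allyl-3-hydroxy-2-(3-methylbutanoyl)-4,4-bis(3-methylbut-2-en-1-yl)cyclohex-2-ene-1,5-dione F1. Its C6–H is then added to acrolein 4 under a bifunctional 6'-hydroxy cinchona alkaloid base catalyst, a known enantioselective route to quaternary carbons from 2-substituted 1,3-dicarbonyl compounds. The route is rejoined at 7.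

Step 5. The enamine may close onto the neighbouring methyl ketone in a five-membered aldol faster than it captures formaldehyde, and the new α-centre may erode by enolisation or retro-aldol loss of formaldehyde. The fallback sets out from 7, in which no ketone is present. The same hydroxymethylation gives (6R)-6-allyl-6-[(2R)-2-formyl-3-hydroxypropyl]-3-hydroxy-2-(3-methylbutanoyl)-4,4-bis(3-methylbut-2-en-1-yl)cyclohex-2-ene-1,5-dione F2. Silylation with TBSCl and imidazole gives its tert-butyldimethylsilyl ether F3, and Tsuji–Wacker oxidation of the allyl group gives the silyl ether of 10, F4. HF·pyridine removes the silyl group and the route is rejoined at 10.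

Step 7. The π-allyl complex may be captured by the triketone oxygen without return, the allylborane may be protonated by the free hydroxyls before it cyclises, or the ketone may be too unreactive. The fallback sets out from 12 and uses a palladium-free Barbier-type allylation. Silylation of the primary hydroxyl (TBSCl, imidazole) gives the mono-silyl ether of 12, F5. PBr3 converts the secondary vinyl carbinol with allylic transposition into the primary E-allylic bromide F6. Indium powder in THF/H2O closes the ring through the allylindium species, by the same chair, to the silyl ether of 14, F7. HF·pyridine then gives 14, where the route is rejoined.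

Further compounds
F1 | step 3 | 6-allyl-3-hydroxy-2-(3-methylbutanoyl)-4,4-bis(3-methylbut-2-en-1-yl)cyclohex-2-ene-1,5-dione | CC(C)=CCC1(CC=C(C)C)C(=O)C(CC=C)C(=O)C(C(=O)CC(C)C)=C1O
F2 | step 5 | (6R)-6-allyl-6-[(2R)-2-formyl-3-hydroxypropyl]-3-hydroxy-2-(3-methylbutanoyl)-4,4-bis(3-methylbut-2-en-1-yl)cyclohex-2-ene-1,5-dione | CC(C)=CCC1(CC=C(C)C)C(=O)[C@@](CC=C)(C[C@H](CO)C=O)C(=O)C(C(=O)CC(C)C)=C1O
F3 | step 5 | tert-butyldimethylsilyl ether of F2 | CC(C)=CCC1(CC=C(C)C)C(=O)[C@@](CC=C)(C[C@H](CO[Si](C)(C)C(C)(C)C)C=O)C(=O)C(C(=O)CC(C)C)=C1O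
F4 | step 5 | tert-butyldimethylsilyl ether of 10 | CC(C)=CCC1(CC=C(C)C)C(=O)[C@@](CC(C)=O)(C[C@H](CO[Si](C)(C)C(C)(C)C)C=O)C(=O)C(C(=O)CC(C)C)=C1O
F5 | step 7 | primary tert-butyldimethylsilyl ether of 12 | CC(C)=CCC1(CC=C(C)C)C(=O)[C@@](CC(C)=O)(C[C@H](CO[Si](C)(C)C(C)(C)C)C(O)C=C)C(=O)C(C(=O)CC(C)C)=C1O
F6 | step 7 | E-allylic bromide, (6S)-6-[(2S,3E)-5-bromo-2-(tert-butyldimethylsilyloxymethyl)pent-3-en-1-yl] analogue of 12 | CC(C)=CCC1(CC=C(C)C)C(=O)[C@@](CC(C)=O)(C[C@H](CO[Si](C)(C)C(C)(C)C)/C=C/CBr)C(=O)C(C(=O)CC(C)C)=C1O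
F7 | step 7 | primary tert-butyldimethylsilyl ether of 14 | CC(C)=CCC1(CC=C(C)C)C(=O)[C@@]2(C[C@H](CO[Si](C)(C)C(C)(C)C)[C@@H](C=C)[C@](C)(O)C2)C(=O)C(C(=O)CC(C)C)=C1O
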